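**Retrosynthetic overview**

Ring numbering: O1–O2–C3–C4–C5–C6; C3 bears the propanoic acid chain (C2′, C1′), C6 bears CH3 and the trienyl chain. The target is traced back, through oxidation of C1′, desilylation and diimide reduction, to a 3,6-dihydro-1,2-dioxine with a C4=C5 double bond.
Key disconnection: the dihydrodioxine is cut at O2–C3 and at C4=C5 into a four-atom unit O2–O1–C6–C5 (a tertiary allylic hydroperoxide) and a two-carbon unit C3–C4 (an allylic mesylate). In the forward direction SN2 at C3 and ring-closing metathesis run in one flask, and this is the only ring made in the route.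
Enabling feature: the O1–O2 bond of the 1,2-dioxane is flanked by C6 and C3, both of which can be allylic carbons, so the ring has an alkene-level form, a cyclic bis-allylic peroxide whose single ring olefin is C4=C5.
Hydroperoxide half: geranylgeraniol, whose C2–C20 map onto C5, C6, the 6-methyl and the whole trienyl chain (C1 is excised), by Sharpless epoxidation, perhydrolysis with inversion at the tertiary carbon, glycol cleavage and methylenation.
Mesylate half: an Evans syn-aldol reaction with acrolein sets C2′ and a C3 carbinol whose configuration is inverted in the key step.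

Key step: step 10

Assumption: the acid-catalysed perhydrolysis of the trisubstituted epoxide (step 2) is taken to proceed with inversion at the tertiary carbon, as borderline SN2 openings of such epoxides normally do.

**Route**

Step 1
Reactants: 1 (2E,6E,10E)-geranylgeraniol
Product: 2 (2R,3R)-2,3-epoxygeranylgeraniol
Conditions: t-BuOOH, Ti(Oi-Pr)4 (cat.), D-(−)-diethyl tartrate (cat.), 4 Å MS, CH2Cl2, −20 °C
Reagents that add atoms: tert-butyl hydroperoxide, CC(C)(C)OO
Why: Sharpless asymmetric epoxidation oxidises only the allylic-alcohol olefin, and D-(−)-tartrate should deliver oxygen to the face that gives the (2R,3R)-epoxide, the mirror image of the L-tartrate outcome known for geraniol-type E-allylic alcohols.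

Step 2
Reactants: 2 (2R,3R)-2,3-epoxygeranylgeraniol
Product: 3 (2R,3S)-3-hydroperoxy-3,7,11,15-tetramethylhexadeca-6,10,14-triene-1,2-diol
Conditions: H2O2 (anhydrous ethereal solution, excess), H3PMo12O40 (phosphomolybdic acid, cat.), Et2O, 0 °C to rt
Reagents that add atoms: hydrogen peroxide, OO
Why: Acid-catalysed perhydrolysis of an epoxide (β-hydroxy hydroperoxide synthesis) should open the activated epoxide at the tertiary carbon in a borderline SN2 manner with inversion, turning (3R) into the (3S)-hydroperoxide that becomes C6 while C2 is untouched.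

Step 3
Reactants: 3 (2R,3S)-3-hydroperoxy-3,7,11,15-tetramethylhexadeca-6,10,14-triene-1,2-diol
Product: 5 (2S)-2-[(2-methoxypropan-2-yl)peroxy]-2,6,10,14-tetramethylpentadeca-5,9,13-trienal, via hydroperoxy aldehyde 4 (not isolated)
Conditions: NaIO4 on silica gel, CH2Cl2, 0 °C; filter; then 2-methoxypropene, PPTS (cat.), CH2Cl2, 0 °C
Reagents that add atoms: 2-methoxypropene, COC(C)=C
Why: Periodate (Malaprade) glycol cleavage excises C1 as formaldehyde and makes C2 the aldehyde carbon that becomes C5, and the labile α-hydroperoxy aldehyde is capped at once by acid-catalysed addition of its O–O–H group to the enol ether (peroxyketal protection), the quaternary stereocentre being unable to epimerise.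

Step 4
Reactants: 5 (2S)-2-[(2-methoxypropan-2-yl)peroxy]-2,6,10,14-tetramethylpentadeca-5,9,13-trienal
Product: 6 (3S)-3-[(2-methoxypropan-2-yl)peroxy]-3,7,11,15-tetramethylhexadeca-1,6,10,14-tetraene
Conditions: Ph3PCH3Br, KN(SiMe3)2, THF, 0 °C; then 5, −78 to 0 °C
Reagents that add atoms: methyltriphenylphosphonium bromide, C[P+](c1ccccc1)(c1ccccc1)c1ccccc1.[Br-]
Why: Wittig methylenation of the non-enolisable aldehyde should be far faster than any attack of the ylide on the hindered tertiary dialkyl peroxide, and it gives the vinyl group whose inner carbon is C5.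

Step 5
Reactants: 6 (3S)-3-[(2-methoxypropan-2-yl)peroxy]-3,7,11,15-tetramethylhexadeca-1,6,10,14-tetraene
Product: 7 (3S)-3-hydroperoxy-3,7,11,15-tetramethylhexadeca-1,6,10,14-tetraene
Conditions: AcOH/THF/H2O (4:2:1), BHT (trace), rt
Reagents that add atoms: none
Why: Mild acid hydrolysis of the peroxyketal, the standard release of a hydroperoxide, should leave the polyene and the stereocentre untouched.

Step 6
Reactants: 8 (S)-4-benzyl-3-propanoyl-1,3-oxazolidin-2-one; 9 acrolein
Product: 10 (4S)-4-benzyl-3-[(2S,3R)-3-hydroxy-2-methylpent-4-enoyl]-1,3-oxazolidin-2-one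
Conditions: n-Bu2BOTf, i-Pr2NEt, CH2Cl2, −78 to 0 °C; acrolein, −78 to 0 °C; then pH 7 buffer, MeOH, 30% H2O2, 0 °C
Reagents that add atoms: none
Why: Evans syn-aldol reaction: the Z-boron enolate reacts through a Zimmerman–Traxler chair in which the benzyl group of the auxiliary fixes the enolate face, giving the (2S,3R) syn adduct that carries the future C2′ methyl group and the C3 oxygen.

Step 7
Reactants: 10 (4S)-4-benzyl-3-[(2S,3R)-3-hydroxy-2-methylpent-4-enoyl]-1,3-oxazolidin-2-one
Product: 11 (2R,3R)-2-methylpent-4-ene-1,3-diol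
Conditions: LiBH4, MeOH (1 equiv), Et2O, 0 °C
Reagents that add atoms: none
Why: Reductive cleavage of the imide by borohydride frees the auxiliary and gives the 1,3-diol without touching either stereocentre.

Step 8
Reactants: 11 (2R,3R)-2-methylpent-4-ene-1,3-diol
Product: 12 (3R,4R)-5-[(tert-butyldimethylsilyl)oxy]-4-methylpent-1-en-3-ol
Conditions: TBSCl (1.05 equiv), imidazole, CH2Cl2, −20 °C
Reagents that add atoms: tert-butyldimethylsilyl chloride, CC(C)(C)[Si](C)(C)Cl
Why: Silylation of the primary hydroxyl should be much faster than that of the hindered allylic secondary one (steric selectivity), and the silyl ether keeps C1′ at an oxidation level that cannot trigger β-elimination at C3.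

Step 9
Reactants: 12 (3R,4R)-5-[(tert-butyldimethylsilyl)oxy]-4-methylpent-1-en-3-ol
Product: 13 (3R,4R)-5-[(tert-butyldimethylsilyl)oxy]-4-methylpent-1-en-3-yl methanesulfonate
Conditions: MsCl, Et3N, CH2Cl2, −40 °C; used at once without purification
Reagents that add atoms: methanesulfonyl chloride, CS(=O)(=O)Cl
Why: Sulfonylation at low temperature converts the C3 hydroxyl into a leaving group with retention of configuration.

Step 10
Reactants: 7 (3S)-3-hydroperoxy-3,7,11,15-tetramethylhexadeca-1,6,10,14-tetraene; 13 (3R,4R)-5-[(tert-butyldimethylsilyl)oxy]-4-methylpent-1-en-3-yl methanesulfonate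
Product: 15 tert-butyl{(2R)-2-[(3S,6S)-6-methyl-6-[(3E,7E)-4,8,12-trimethyltrideca-3,7,11-trien-1-yl]-3,6-dihydro-1,2-dioxin-3-yl]propoxy}dimethylsilane, via bis-allylic peroxide 14 (not isolated)
Conditions: 7, KOt-Bu (1.0 equiv), 18-crown-6, THF, −40 °C; 13 (1.3 equiv), −40 to 0 °C; AcOH (0.2 equiv); then dilute with degassed CH2Cl2 (5 mM), Hoveyda–Grubbs second-generation catalyst RuCl2(H2IMes)(=CH–C6H4-2-Oi-Pr) (cat.), 35 °C; ethyl vinyl ether quench
Reagents that add atoms: none
Why: The potassium peroxide anion of 7, an α-effect nucleophile of low basicity, displaces the allylic mesylate of 13 at C3 by SN2 with inversion (O2–C3), and the resulting bis-allylic peroxide 14 is closed by ring-closing metathesis of its two vinyl groups, the ruthenium alkylidene loading on the less hindered C4 vinyl group and expelling ethene as the C4=C5 bond forms. The closest known reaction types are the base-mediated alkylation of tertiary hydroperoxides by secondary sulfonates or triflates, which runs with inversion, and diene ring-closing metathesis to six-membered allylic heterocycles, olefin metathesis being tolerant of dialkyl peroxides. The only ring formed, the 3,6-dihydro-1,2-dioxine O1–O2–C3–C4=C5–C6, closes by metathesis between two monosubstituted olefins, a six-membered closure in which the ring enforces the cis double bond. No stereocentre is made from a prochiral atom: C3 arrives with inverted configuration (3R mesylate to 3S peroxide) under control of the aldol-derived carbinol, while C6 and C2′ are spectators, so two enantiopure halves merge into one diastereomer. The step needs direct SN2 in preference to SN2′ attack or elimination, which the soft, weakly basic peroxide anion and exactly one equivalent of base should secure, and it needs vinyl–vinyl closure in preference to cyclopentene formation onto the nearest trisubstituted chain olefin, which the much higher metathesis reactivity of monosubstituted olefins and a phosphine-free catalyst (no peroxide reduction) should secure.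

Step 11
Reactants: 15 tert-butyl{(2R)-2-[(3S,6S)-6-methyl-6-[(3E,7E)-4,8,12-trimethyltrideca-3,7,11-trien-1-yl]-3,6-dihydro-1,2-dioxin-3-yl]propoxy}dimethylsilane
Product: 16 tert-butyl{(2R)-2-[(3S,6S)-6-methyl-6-[(3E,7E)-4,8,12-trimethyltrideca-3,7,11-trien-1-yl]-1,2-dioxan-3-yl]propoxy}dimethylsilane
Conditions: KO2C–N=N–CO2K (excess), AcOH (slow addition), CH2Cl2/MeOH, 0 °C to rt
Reagents that add atoms: none
Why: Diimide reduction (concerted syn transfer of two hydrogens) should take the cis-disubstituted ring olefin much faster than the three trisubstituted chain olefins and leaves the O–O bond alone, so C4–C5 reaches the saturated level without any new stereocentre.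

Step 12
Reactants: 16 tert-butyl{(2R)-2-[(3S,6S)-6-methyl-6-[(3E,7E)-4,8,12-trimethyltrideca-3,7,11-trien-1-yl]-1,2-dioxan-3-yl]propoxy}dimethylsilane
Product: 17 (2R)-2-[(3S,6S)-6-methyl-6-[(3E,7E)-4,8,12-trimethyltrideca-3,7,11-trien-1-yl]-1,2-dioxan-3-yl]propan-1-ol
Conditions: n-Bu4NF, AcOH, THF, 0 °C to rt
Reagents that add atoms: none
Why: Fluoride desilylation buffered with acetic acid should remove the silyl ether without base-induced Kornblum–DeLaMare cleavage at the C3–H of the peroxide.

Step 13
Reactants: 17 (2R)-2-[(3S,6S)-6-methyl-6-[(3E,7E)-4,8,12-trimethyltrideca-3,7,11-trien-1-yl]-1,2-dioxan-3-yl]propan-1-ol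
Product: 18 (2S)-2-[(3S,6S)-6-methyl-6-[(3E,7E)-4,8,12-trimethyltrideca-3,7,11-trien-1-yl]-1,2-dioxan-3-yl]propanoic acid (CNP0179915.1)
Conditions: TEMPO (cat.), PhI(OAc)2 (2.5 equiv), MeCN/pH 7 phosphate buffer, 0 °C to rt
Reagents that add atoms: water, O
Why: Oxoammonium (TEMPO) oxidation with PhI(OAc)2 as terminal oxidant takes the primary alcohol through the aldehyde hydrate to the acid under near-neutral, chlorine-free conditions that should spare the dialkyl peroxide, the trisubstituted olefins and the C2′ stereocentre (the descriptor changes from R to S only because C1′ gains priority).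

**Compound list**

1 | (2E,6E,10E)-geranylgeraniol, (2E,6E,10E)-3,7,11,15-tetramethylhexadeca-2,6,10,14-tetraen-1-ol | CC(C)=CCC/C(C)=C/CC/C(C)=C/CC/C(C)=C/CO | starting material
2 | (2R,3R)-2,3-epoxygeranylgeraniol, [(2R,3R)-3-methyl-3-[(3E,7E)-4,8,12-trimethyltrideca-3,7,11-trien-1-yl]oxiran-2-yl]methanol | CC(C)=CCC/C(C)=C/CC/C(C)=C/CC[C@@]1(C)O[C@@H]1CO | intermediate
3 | (2R,3S,6E,10E)-3-hydroperoxy-3,7,11,15-tetramethylhexadeca-6,10,14-triene-1,2-diol | CC(C)=CCC/C(C)=C/CC/C(C)=C/CC[C@]([C@H](O)CO)(C)OO | intermediate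
4 | (2S,5E,9E)-2-hydroperoxy-2,6,10,14-tetramethylpentadeca-5,9,13-trienal | CC(C)=CCC/C(C)=C/CC/C(C)=C/CC[C@](C=O)(C)OO | intermediate
5 | (2S,5E,9E)-2-[(2-methoxypropan-2-yl)peroxy]-2,6,10,14-tetramethylpentadeca-5,9,13-trienal | CC(C)=CCC/C(C)=C/CC/C(C)=C/CC[C@](C=O)(C)OOC(C)(C)OC | intermediate
6 | (3S,6E,10E)-3-[(2-methoxypropan-2-yl)peroxy]-3,7,11,15-tetramethylhexadeca-1,6,10,14-tetraene | CC(C)=CCC/C(C)=C/CC/C(C)=C/CC[C@](C=C)(C)OOC(C)(C)OC | intermediate
7 | (3S,6E,10E)-3-hydroperoxy-3,7,11,15-tetramethylhexadeca-1,6,10,14-tetraene | CC(C)=CCC/C(C)=C/CC/C(C)=C/CC[C@](C=C)(C)OO | intermediate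
8 | (S)-4-benzyl-3-propanoyl-1,3-oxazolidin-2-one | CCC(=O)N1[C@@H](Cc2ccccc2)COC1=O | starting material
9 | acrolein | C=CC=O | starting material
10 | (4S)-4-benzyl-3-[(2S,3R)-3-hydroxy-2-methylpent-4-enoyl]-1,3-oxazolidin-2-one | C=C[C@@H](O)[C@H](C)C(=O)N1[C@@H](Cc2ccccc2)COC1=O | intermediate
11 | (2R,3R)-2-methylpent-4-ene-1,3-diol | C=C[C@@H](O)[C@H](C)CO | intermediate
12 | (3R,4R)-5-[(tert-butyldimethylsilyl)oxy]-4-methylpent-1-en-3-ol | C=C[C@@H](O)[C@H](C)CO[Si](C)(C)C(C)(C)C | intermediate
13 | (3R,4R)-5-[(tert-butyldimethylsilyl)oxy]-4-methylpent-1-en-3-yl methanesulfonate | C=C[C@@H](OS(C)(=O)=O)[C@H](C)CO[Si](C)(C)C(C)(C)C | intermediate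
14 | bis-allylic peroxide, tert-butyl{[(2R,3S)-2-methyl-3-{[(3S,6E,10E)-3,7,11,15-tetramethylhexadeca-1,6,10,14-tetraen-3-yl]peroxy}pent-4-en-1-yl]oxy}dimethylsilane | CC(C)=CCC/C(C)=C/CC/C(C)=C/CC[C@](C=C)(C)OO[C@@H](C=C)[C@H](C)CO[Si](C)(C)C(C)(C)C | intermediate
15 | tert-butyl{(2R)-2-[(3S,6S)-6-methyl-6-[(3E,7E)-4,8,12-trimethyltrideca-3,7,11-trien-1-yl]-3,6-dihydro-1,2-dioxin-3-yl]propoxy}dimethylsilane | CC(C)=CCC/C(C)=C/CC/C(C)=C/CC[C@@]1(C)C=C[C@@H]([C@H](C)CO[Si](C)(C)C(C)(C)C)OO1 | intermediate
16 | tert-butyl{(2R)-2-[(3S,6S)-6-methyl-6-[(3E,7E)-4,8,12-trimethyltrideca-3,7,11-trien-1-yl]-1,2-dioxan-3-yl]propoxy}dimethylsilane | CC(C)=CCC/C(C)=C/CC/C(C)=C/CC[C@@]1(C)CC[C@@H]([C@H](C)CO[Si](C)(C)C(C)(C)C)OO1 | intermediate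
17 | (2R)-2-[(3S,6S)-6-methyl-6-[(3E,7E)-4,8,12-trimethyltrideca-3,7,11-trien-1-yl]-1,2-dioxan-3-yl]propan-1-ol | CC(C)=CCC/C(C)=C/CC/C(C)=C/CC[C@@]1(C)CC[C@@H]([C@H](C)CO)OO1 | intermediate
18 | (2S)-2-[(3S,6S)-6-methyl-6-[(3E,7E)-4,8,12-trimethyltrideca-3,7,11-trien-1-yl]-1,2-dioxan-3-yl]propanoic acid | CC(C)=CCC/C(C)=C/CC/C(C)=C/CC[C@@]1(C)CC[C@@H]([C@H](C)C(=O)O)OO1 | target

**Step count and risks**

Total step count: 13. Longest linear sequence: 9 steps (steps 1–5 and 10–13).

Steps most likely to fail:

Step 10. The hindered peroxide anion may attack the vinyl terminus (SN2′) or act as a base and eliminate the allylic mesylate instead of substituting at C3. In the metathesis stage the C6 vinyl group may close onto the nearest trisubstituted chain olefin (cyclopentene formation), or the catalyst may isomerise the dihydrodioxine. The fallback forms the two bonds in separate, individually precedented steps; it sets out from aldehyde 5 and rejoins the route at 16. Wittig reaction of 5 with Ph3P=CHCHO should give the (E)-enal F1. An Evans syn-aldol reaction of the boron enolate of 8 with F1 should give the allylic alcohol F2. Diimide reduction of its disubstituted olefin should give the saturated imide F3, and borohydride cleavage of the auxiliary the diol F4. Silylation of the primary hydroxyl should give the silyl ether F5, and mesylation the secondary mesylate F6. Hydrolysis of the peroxyketal (AcOH/THF/H2O) should give the hydroperoxy mesylate F7. Treatment with KOt-Bu and 18-crown-6 in THF should then close the ring by intramolecular 6-exo-tet displacement with inversion at C3 to give 16.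

Step 2. Partial ionisation to the tertiary cation may erode the stereochemical fidelity at the future C6, some opening may occur at C2, and peroxomolybdate species may oxidise chain olefins. The fallback replaces stereospecific synthesis by resolution; it sets out from hydroperoxide 7 of insufficient purity and returns to 7. Acid-catalysed addition (PPTS) of 7 to (1R,2S)-2-phenylcyclohexyl 2-propenyl ether should give diastereomeric peroxyketals. The diastereomer with the (S)-configured peroxide carbon, peroxyketal F8, would be separated by chromatography and cleaved with AcOH/THF/H2O to return stereochemically pure 7.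

Step 3. The free α-hydroperoxy aldehyde may dimerise to peroxyhemiacetals or fragment by C–C cleavage (to the methyl ketone and formic acid) before the hydroperoxide is capped. The fallback never forms a free α-hydroperoxy aldehyde; it sets out from hydroperoxy diol 3 and rejoins the route at 14. The hydroperoxide of 3, the only O–H acidic enough for one equivalent of KOt-Bu (18-crown-6, THF), would be alkylated with mesylate 13 to give the peroxide diol F9. Periodate cleavage should give the α-(alkylperoxy) aldehyde F10, and Wittig methylenation (Ph3P=CH2) the bis-allylic peroxide 14. Isolated 14 would then be closed to 15 under the metathesis conditions of step 10.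

Further compounds

F1 | step 10 | (2E,4S,7E,11E)-4-[(2-methoxypropan-2-yl)peroxy]-4,8,12,16-tetramethylheptadeca-2,7,11,15-tetraenal | CC(C)=CCC/C(C)=C/CC/C(C)=C/CC[C@](/C=C/C=O)(C)OOC(C)(C)OC
F2 | step 10 | (4S)-4-benzyl-3-[(2S,3R,4E,6S,9E,13E)-3-hydroxy-6-[(2-methoxypropan-2-yl)peroxy]-2,6,10,14,18-pentamethylnonadeca-4,9,13,17-tetraenoyl]-1,3-oxazolidin-2-one | CC(C)=CCC/C(C)=C/CC/C(C)=C/CC[C@](/C=C/[C@@H](O)[C@H](C)C(=O)N1[C@@H](Cc2ccccc2)COC1=O)(C)OOC(C)(C)OC
F3 | step 10 | (4S)-4-benzyl-3-[(2S,3R,6S,9E,13E)-3-hydroxy-6-[(2-methoxypropan-2-yl)peroxy]-2,6,10,14,18-pentamethylnonadeca-9,13,17-trienoyl]-1,3-oxazolidin-2-one | CC(C)=CCC/C(C)=C/CC/C(C)=C/CC[C@](CC[C@@H](O)[C@H](C)C(=O)N1[C@@H](Cc2ccccc2)COC1=O)(C)OOC(C)(C)OC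
F4 | step 10 | (2R,3R,6S,9E,13E)-6-[(2-methoxypropan-2-yl)peroxy]-2,6,10,14,18-pentamethylnonadeca-9,13,17-triene-1,3-diol | CC(C)=CCC/C(C)=C/CC/C(C)=C/CC[C@](CC[C@@H](O)[C@H](C)CO)(C)OOC(C)(C)OC
F5 | step 10 | (2R,3R,6S,9E,13E)-1-[(tert-butyldimethylsilyl)oxy]-6-[(2-methoxypropan-2-yl)peroxy]-2,6,10,14,18-pentamethylnonadeca-9,13,17-trien-3-ol | CC(C)=CCC/C(C)=C/CC/C(C)=C/CC[C@](CC[C@@H](O)[C@H](C)CO[Si](C)(C)C(C)(C)C)(C)OOC(C)(C)OC
F6 | step 10 | (2R,3R,6S,9E,13E)-1-[(tert-butyldimethylsilyl)oxy]-6-[(2-methoxypropan-2-yl)peroxy]-2,6,10,14,18-pentamethylnonadeca-9,13,17-trien-3-yl methanesulfonate | CC(C)=CCC/C(C)=C/CC/C(C)=C/CC[C@](CC[C@@H](OS(C)(=O)=O)[C@H](C)CO[Si](C)(C)C(C)(C)C)(C)OOC(C)(C)OC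
F7 | step 10 | (2R,3R,6S,9E,13E)-1-[(tert-butyldimethylsilyl)oxy]-6-hydroperoxy-2,6,10,14,18-pentamethylnonadeca-9,13,17-trien-3-yl methanesulfonate | CC(C)=CCC/C(C)=C/CC/C(C)=C/CC[C@](CC[C@@H](OS(C)(=O)=O)[C@H](C)CO[Si](C)(C)C(C)(C)C)(C)OO
F8 | step 2 | (3S,6E,10E)-3-({2-[(1R,2S)-2-phenylcyclohexyl]oxypropan-2-yl}peroxy)-3,7,11,15-tetramethylhexadeca-1,6,10,14-tetraene | CC(C)=CCC/C(C)=C/CC/C(C)=C/CC[C@](C=C)(C)OOC(C)(C)O[C@@H]1CCCC[C@H]1c1ccccc1
F9 | step 3 | (2R,3S,6E,10E)-3-{[(3S,4R)-5-[(tert-butyldimethylsilyl)oxy]-4-methylpent-1-en-3-yl]peroxy}-3,7,11,15-tetramethylhexadeca-6,10,14-triene-1,2-diol | CC(C)=CCC/C(C)=C/CC/C(C)=C/CC[C@]([C@H](O)CO)(C)OO[C@@H](C=C)[C@H](C)CO[Si](C)(C)C(C)(C)C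
F10 | step 3 | (2S,5E,9E)-2-{[(3S,4R)-5-[(tert-butyldimethylsilyl)oxy]-4-methylpent-1-en-3-yl]peroxy}-2,6,10,14-tetramethylpentadeca-5,9,13-trienal | CC(C)=CCC/C(C)=C/CC/C(C)=C/CC[C@](C=O)(C)OO[C@@H](C=C)[C@H](C)CO[Si](C)(C)C(C)(C)C
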